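The numbers in the tables were generated by integration with constants of no real substance; scatter was added.

Compare what has left the solid with what has become product in the north run, which is the very flask asked about: at 0.333 min the solid substrate has lost 61.1 % of the charge, more than the 9.3 % counted as product.

- north: solid substrate 5 mM; the very flask that is asked about, followed so far
- flask: solid substrate 5.0 mM; time 30 min

- north (time / min: intermediate / %, product / %, solid substrate / %): 0.167: 12.6, 2.2, 68.5; 0.333: 25.3, 9.3, 38.9; 0.667: 31.7, 33.7, 0; 1.33: 12.3, 62.6, 0.3; 3.00: 4.8, 88.0, 0; 6.00: 1.4, 96.7, 0

(each reading ± 1 percentage point)

- amounts and yields of product count crystals too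
- given per volume of solution although it is solid: solid substrate, crystals
- steps under discussion: intermediate <-> product; starting material <-> intermediate; solid substrate <-> starting material; crystals <-> product; starting material <-> dormant form
- at the start none of the solid substrate is in solution

* when, up to 30 min, the flask holds most intermediate
* the amount of intermediate, in percent of the solid substrate charged, at that time
* the first time at which intermediate reaches 17 %, in the same percent, in min

Where is the rest? It is dissolved, as starting material, intermediate and dormant form. I call this pool the fraction left: the charge minus solid minus product, crystals included.

How much of that pool is intermediate? At 0.667 min, with the solid reading 0 %, the ratio of [intermediate] to the fraction left reads 0.478. This is the pool share.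

Why trust one reading? At 0.333 min the same ratio reads 0.488. By 1.33 min it has fallen to 0.332, so I use it around the peak and not at later times.

When does [intermediate] peak? The pool grows while the solid feeds it: between the first two readings the solid lost 30 percentage points and product gained 7.1 points. By 0.667 min the solid reads 0 %, and with that feed ended the pool shrinks as product rises. The line through those two solid readings reaches zero at 0.551 min.

How much then? Interpolated product is 25.2 %, which leaves 74.8 %, and the share makes that 35.7 % intermediate.

The forecast gives 34 % at 0.55 min, with 17 % reached at 0.225 min, holding that “the maximum should sit around the moment the solid runs out”. My amount stands above its amount.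

The flask gives 34.4 % at 0.591 min, and reaches 17 % at 0.217 min.

    intermediate ⇌ product (K = 2.50, k = 0.0411 s⁻¹)
    starting material ⇌ intermediate (K = 2.99, k = 0.235 s⁻¹)
    solid substrate ⇌ starting material, rate k3*(cs3 - [starting material]) while solid is left; crystals form when [starting material] > cs3 (solubility = 3.30 mM, k = 0.0558 s⁻¹)
    crystals ⇌ product, rate k4*(cs4 - [product]) while solid is left; crystals form when [product] > cs4 (solubility = 0.190 mM, k = 3.17 s⁻¹)
    starting material ⇌ dormant form (K = 2.37, k = 0.0577 s⁻¹)

At 0.591 min this flask holds 0 % solid and 27.6 % product, so 72.4 % is left, and the share makes that 34.6 %, beside the 34.4 % of intermediate standing there. For the neighbour flask, charged with 3.0 mM, take the solid entering at the north rate in mM per minute. On that reckoning the line for the solid reaches zero at 0.331 min, close to 0.333 min, when the north product in mM is 15.5 % of this smaller charge. That leaves 84.5 %, and the share gives 40.4 % intermediate. The neighbour's simulated peak is 41.6 %.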